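Everything rests on cutting the C3–C4 bond of ring A. The key step exploits the gem-dimethyl quaternary carbon C4 beside the ring-fusion carbon C5: seen backwards, C4 with its two methyls is an isopropenyl substituent on a cyclohexenone that already is ring B (C5–C10, C7=C8 olefin, C17 methyl), which is (S)-carvone. The precursor is therefore carvone carrying at C10 a methyl group and, trans to the isopropenyl group, a 2-(methoxycarbonyl)allyl arm. One iron-hydride hydrogen-atom transfer converts the isopropenyl group into a tertiary radical at C4 that adds to the acrylate CH2 (C3), closing ring A as a trans-decalin and creating the quaternary centre in a single operation.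

Key step: step 3

Remark: labdane numbering (C1–C20) is used for all bicyclic compounds; 4 is carried as a mixture of epimers at the methyl-bearing carbon and 8–10 as mixtures of C2 epimers, because both centres are erased later; the side chain is introduced as a conjugated Weinreb amide so that the ring B olefin is the only electron-rich olefin during the two allylic oxidations.

Step 1
Reactants: 1 (S)-(+)-carvone; 2 iodomethane
Product: 4 (5S)-2,6-dimethyl-5-(prop-1-en-2-yl)cyclohex-2-en-1-one (6-methylcarvone; epimer mixture at C6 of the carvone ring), via lithium enolate 3 (not isolated)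
Conditions: LiN(i-Pr)2, THF, −78 °C; then MeI, −78 → 0 °C
Reagents that add atoms: iodomethane (compound 2), CI
Why: Kinetic deprotonation by LiN(i-Pr)2 occurs at the only alpha-prime CH2 of the enone (carvone C6, the future C10) and the cross-conjugated enolate is C-methylated in an SN2 enolate alkylation; the new centre forms as an epimer mixture that is erased when this carbon is enolised again in step 2.

Step 2
Reactants: 4 6-methylcarvone; 5 methyl 2-(bromomethyl)acrylate
Product: 7 methyl 2-{[(1R,6R)-1,3-dimethyl-2-oxo-6-(prop-1-en-2-yl)cyclohex-3-en-1-yl]methyl}prop-2-enoate (acrylate arm trans to the isopropenyl group; C10 methyl cis to it), via lithium enolate 6 (not isolated)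
Conditions: LiN(i-Pr)2, THF, −78 °C; then 5, DMPU, −78 → −20 °C
Reagents that add atoms: methyl 2-(bromomethyl)acrylate (compound 5), C=C(CBr)C(=O)OC
Why: The same alpha-prime carbon is deprotonated again and the tetrasubstituted enolate is alkylated by the allylic bromide (enolate alkylation, by SN2 or SN2' addition–elimination, which give the same product) on the ring face anti to the neighbouring C5 isopropenyl group, which sets the quaternary C10 centre with the acrylate arm trans to the isopropenyl group.

Step 3
Reactants: 7 doubly alkylated carvone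
Product: 8 methyl (4aR,8aR)-4,4,7,8a-tetramethyl-8-oxo-1,2,3,4,4a,5,8,8a-octahydronaphthalene-2-carboxylate (trans-fused 7-en-9-one with the ester at C2; C2 epimers)
Conditions: Fe(acac)3 (30 mol %), PhSiH3, EtOH/(CH2OH)2 (5:1), 60 °C
Reagents that add atoms: none
Why: Fe(acac)3 and PhSiH3 in ethanol generate an iron hydride that transfers a hydrogen atom to the terminal CH2 of the electron-rich 1,1-disubstituted isopropenyl olefin, the resulting nucleophilic tertiary C4 radical adds to the unsubstituted terminus C3 of the acrylate, and the alpha-ester radical at C2 is reduced by divalent iron and protonated by the solvent. The closest known reaction type is the iron-hydride hydrogen-atom-transfer reductive olefin coupling (a radical Giese addition) in its intramolecular form that creates a quaternary carbon. Ring A closes in the 6-endo-trig mode, which is preferred over 5-exo attack because the latter would have to strike the fully substituted, ester-bearing C2 against the polarity of the acceptor. The only new stereocentre is C2, which is not controlled and need not be because the ester is excised in steps 4 and 5, while the trans ring fusion follows from the existing C5 and C10 centres, whose two reacting arms are trans on ring B. The step needs chemoselective hydrogen-atom transfer to the isopropenyl group, which is secured because the acrylate and the ring B enone are electron-poor olefins that accept radicals and not hydrogen atoms, and because the enone carbons C7 and C8 are out of reach of the C4 radical (4-exo or 5-endo).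

Step 4
Reactants: 8 bicyclic methyl ester
Product: 9 (4aR,8aR)-4,4,7,8a-tetramethyl-8-oxo-1,2,3,4,4a,5,8,8a-octahydronaphthalene-2-carboxylic acid (C2 epimers)
Conditions: LiOH, THF/MeOH/H2O, 40 °C; then aq. HCl
Reagents that add atoms: lithium hydroxide, [Li+].[OH-]
Why: Saponification (ester hydrolysis) of the unhindered secondary methyl ester should leave the enone, which carries no base-labile group, untouched, and no stereocentre is formed.

Step 5
Reactants: 9 carboxylic acid
Product: 11 (4aR,8aR)-2,5,5,8a-tetramethyl-4a,5,6,7,8,8a-hexahydronaphthalen-1(4H)-one (trans-fused 7-en-9-one; 11-nor-ent-drim-7-en-9-one), via Barton ester 10 (not isolated)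
Conditions: N-hydroxypyridine-2-thione, DCC, DMAP (cat.), CH2Cl2, 0 °C → rt, dark; then t-BuSH, hν (tungsten lamp), PhH, rt
Reagents that add atoms: none
Why: Barton reductive decarboxylation, in which carbodiimide coupling gives the O-acyl thiohydroxamate and its visible-light homolysis releases CO2 and a secondary C2 radical that abstracts hydrogen from t-BuSH, removes the C2 stereocentre and should not affect the remote enone.

Step 6
Reactants: 11 trans-fused 7-en-9-one
Product: 12 (4aR,8aR)-2,5,5,8a-tetramethyl-1-methylidene-1,4,4a,5,6,7,8,8a-octahydronaphthalene (ent-drima-7,9(11)-diene)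
Conditions: Ph3PCH3Br, KOt-Bu, toluene, 90 °C
Reagents that add atoms: methyltriphenylphosphonium bromide, C[P+](c1ccccc1)(c1ccccc1)c1ccccc1.[Br-]
Why: Wittig methylenation with Ph3P=CH2 at elevated temperature, the usual protocol for hindered ketones, should convert the C9 carbonyl (which has no alpha hydrogen to enolise) into the exocyclic C9=C11 olefin by 1,2-addition, and no stereocentre is formed.

Step 7
Reactants: 13 diethyl methylmalonate; 14 iodoform
Product: 16 diethyl 2-(diiodomethyl)-2-methylmalonate, via sodium enolate 15 (not isolated)
Conditions: NaH, Et2O, reflux; then CHI3, reflux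
Reagents that add atoms: iodoform (compound 14), IC(I)I
Why: C-alkylation of the sodium malonate enolate by iodoform (enolate alkylation, the established entry to diiodomethyl malonates) places the CHI2 group on the quaternary carbon, and no stereocentre is formed.

Step 8
Reactants: 16 diiodomethyl malonate
Product: 18 (E)-3-iodo-2-methylprop-2-enoic acid, via dipotassium dicarboxylate 17 (not isolated)
Conditions: KOH, EtOH/H2O, reflux; then aq. HCl
Reagents that add atoms: potassium hydroxide, [K+].[OH-]
Why: Saponification of both esters followed by decarboxylative elimination of iodide from the dicarboxylate (a Grob-type fragmentation) should give the beta-iodoacrylic acid as the more stable E isomer, with iodine trans to the carboxyl group.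

Step 9
Reactants: 18 (E)-3-iodo-2-methylprop-2-enoic acid
Product: 20 (E)-3-iodo-N-methoxy-N,2-dimethylprop-2-enamide, via acid chloride 19 (not isolated)
Conditions: (COCl)2, DMF (cat.), CH2Cl2, 0 °C → rt; then MeNH(OMe)·HCl, pyridine, CH2Cl2, 0 °C → rt
Reagents that add atoms: N,O-dimethylhydroxylamine hydrochloride, CNOC.Cl
Why: Acid chloride formation and acylation of N,O-dimethylhydroxylamine (Weinreb amide synthesis) should proceed without touching the alkenyl iodide or its E geometry.

Step 10
Reactants: 12 ent-drima-7,9(11)-diene; 20 alkenyl iodide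
Product: 22 N-methoxy-N-methyl amide of 15-nor-ent-labda-7,12(E)-dien-14-oic acid (C11 arm syn to the C10 methyl), via alkylborane 21 (not isolated)
Conditions: 9-BBN, THF, 0 °C → rt; then H2O, 20, Pd(dppf)Cl2 (5 mol %), AsPh3, Cs2CO3, DMF, rt
Reagents that add atoms: (E)-3-iodo-N-methoxy-N,2-dimethylprop-2-enamide (compound 20), C/C(=C\I)C(=O)N(C)OC
Why: 9-BBN hydroborates only the terminal 1,1-disubstituted C9=C11 olefin (anti-Markovnikov, boron on C11) from the face opposite the axial C10 methyl, so that H-9 ends anti and the C11 arm syn to that methyl, and the B-alkyl Suzuki–Miyaura coupling of the alkylborane with the alkenyl iodide then forms C11–C12 with retention of the E geometry.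

Step 11
Reactants: 22 side-chain amide with the C7=C8 olefin
Product: 23 17-hydroxy derivative of 22
Conditions: SeO2 (cat.), t-BuOOH, CH2Cl2, rt
Reagents that add atoms: selenium dioxide, O=[Se]=O; tert-butyl hydroperoxide, CC(C)(C)OO
Why: SeO2 allylic oxidation (ene reaction then [2,3]-sigmatropic shift, with t-BuOOH as reoxidant so that the reaction stops mainly at the alcohol) attacks the more substituted end of the only electron-rich olefin C7=C8 at its methyl group C17 in preference to the C9 methine, while the conjugated amide olefin is inert, and no stereocentre is formed.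

Step 12
Reactants: 23 C17 allylic alcohol
Product: 24 17-acetoxy derivative of 22
Conditions: Ac2O, pyridine, DMAP (cat.), CH2Cl2, rt
Reagents that add atoms: acetic anhydride, CC(=O)OC(C)=O
Why: DMAP-catalysed acetylation protects the primary allylic hydroxyl, which would otherwise be oxidised to an enal in step 13 and deactivate the olefin, and no stereocentre is affected.

Step 13
Reactants: 24 C17 acetate
Product: 25 17-acetoxy-6-oxo derivative of 22 (7-en-6-one)
Conditions: CrO3, 3,5-dimethylpyrazole, CH2Cl2, −20 °C
Reagents that add atoms: chromium trioxide, O=[Cr](=O)=O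
Why: Allylic oxidation with the CrO3–3,5-dimethylpyrazole complex, a reaction type established for trisubstituted cyclohexenes of this kind, should convert the ring methylene C6 next to the C7=C8 olefin into the conjugated ketone while the electron-poor amide olefin and the ester stay intact; C5 and C9 keep their more stable trans-fused and equatorial arrangements.

Step 14
Reactants: 25 7-en-6-one
Product: 26 6,17-dihydroxy-15-nor-ent-labda-7,12(E)-dien-14-al (6-hydroxyl syn to the C10 methyl)
Conditions: i-Bu2AlH (excess), CH2Cl2, −78 → −40 °C; then aq. potassium sodium tartrate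
Reagents that add atoms: none
Why: Excess i-Bu2AlH should carry out three hydride reductions at once, since the Weinreb amide stops at the chelated hemiaminal that gives the enal on work-up, the acetate is cleaved, and the C6 ketone undergoes 1,2-reduction by hydride delivery to the face opposite the syn-axial C10 and C4 methyl groups, which places the new 6-hydroxyl syn to the C10 methyl.

Step 15
Reactants: 26 diol enal
Product: 27 ent-labda-7,12(E),14-triene-6,17-diol
Conditions: Ph3PCH3Br, KN(SiMe3)2, THF, 0 °C; then 26, −78 → 0 °C
Reagents that add atoms: methyltriphenylphosphonium bromide, C[P+](c1ccccc1)(c1ccccc1)c1ccccc1.[Br-]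
Why: Wittig methylenation of the unhindered enal with excess Ph3P=CH2 at low temperature (the two hydroxyls are carried as alkoxides) should build the terminal C14=C15 olefin without touching the trisubstituted E olefin or any stereocentre.

Step 16
Reactants: 27 triene diol
Product: 28 [(1S,4S,4aR,8aS)-4-acetoxy-5,5,8a-trimethyl-1-[(2E)-3-methylpenta-2,4-dien-1-yl]-1,4,4a,5,6,7,8,8a-octahydronaphthalen-2-yl]methyl acetate (target)
Conditions: Ac2O, DMAP, pyridine, CH2Cl2, rt → 40 °C
Reagents that add atoms: acetic anhydride, CC(=O)OC(C)=O
Why: DMAP-catalysed acetylation should esterify both the primary allylic C17 hydroxyl and, more slowly, the hindered axial C6 hydroxyl without affecting the diene or any stereocentre, which gives the target.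

Compound list
1 | (S)-(+)-carvone | CC1=CC[C@@H](CC1=O)C(C)=C | starting material
2 | iodomethane | CI | starting material
3 | kinetic lithium enolate of 1 | CC1=CC[C@@H](C=C1O[Li])C(C)=C | intermediate
4 | (5S)-2,6-dimethyl-5-(prop-1-en-2-yl)cyclohex-2-en-1-one (epimer mixture at the new methyl-bearing carbon) | CC1=CC[C@@H](C(C)C1=O)C(C)=C | intermediate
5 | methyl 2-(bromomethyl)acrylate | C=C(CBr)C(=O)OC | starting material
6 | lithium enolate of 4 | CC1=CC[C@@H](C(C)=C1O[Li])C(C)=C | intermediate
7 | methyl 2-{[(1R,6R)-1,3-dimethyl-2-oxo-6-(prop-1-en-2-yl)cyclohex-3-en-1-yl]methyl}prop-2-enoate | O=C1C(C)=CC[C@H](C(C)=C)[C@@]1(C)CC(=C)C(=O)OC | intermediate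
8 | methyl (4aR,8aR)-4,4,7,8a-tetramethyl-8-oxo-1,2,3,4,4a,5,8,8a-octahydronaphthalene-2-carboxylate (C2 epimers) | O=C1C(C)=CC[C@@H]2C(C)(C)CC(C(=O)OC)C[C@@]12C | intermediate
9 | (4aR,8aR)-4,4,7,8a-tetramethyl-8-oxo-1,2,3,4,4a,5,8,8a-octahydronaphthalene-2-carboxylic acid (C2 epimers) | O=C1C(C)=CC[C@@H]2C(C)(C)CC(C(=O)O)C[C@@]12C | intermediate
10 | Barton ester of 9 (2-thioxopyridin-1(2H)-yl ester) | O=C1C(C)=CC[C@@H]2C(C)(C)CC(C(=O)ON3C=CC=CC3=S)C[C@@]12C | intermediate
11 | (4aR,8aR)-2,5,5,8a-tetramethyl-4a,5,6,7,8,8a-hexahydronaphthalen-1(4H)-one | O=C1C(C)=CC[C@@H]2C(C)(C)CCC[C@@]12C | intermediate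
12 | (4aR,8aR)-2,5,5,8a-tetramethyl-1-methylidene-1,4,4a,5,6,7,8,8a-octahydronaphthalene (ent-drima-7,9(11)-diene) | C=C1C(C)=CC[C@@H]2C(C)(C)CCC[C@@]12C | intermediate
13 | diethyl methylmalonate | CCOC(=O)C(C)C(=O)OCC | starting material
14 | iodoform | IC(I)I | starting material
15 | sodium enolate of 13 | CCOC(=O)C(C)=C(OCC)O[Na] | intermediate
16 | diethyl 2-(diiodomethyl)-2-methylmalonate | CCOC(=O)C(C)(C(I)I)C(=O)OCC | intermediate
17 | dipotassium 2-(diiodomethyl)-2-methylmalonate | [K+].[K+].[O-]C(=O)C(C)(C(I)I)C([O-])=O | intermediate
18 | (E)-3-iodo-2-methylprop-2-enoic acid | C/C(=C\I)C(=O)O | intermediate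
19 | (E)-3-iodo-2-methylprop-2-enoyl chloride | C/C(=C\I)C(=O)Cl | intermediate
20 | (E)-3-iodo-N-methoxy-N,2-dimethylprop-2-enamide | C/C(=C\I)C(=O)N(C)OC | intermediate
21 | 9-(ent-drim-7-en-11-yl)-9-borabicyclo[3.3.1]nonane (C11 arm syn to the C10 methyl) | C(B1C2CCCC1CCC2)[C@@H]3C(C)=CC[C@@H]4C(C)(C)CCC[C@@]34C | intermediate
22 | N-methoxy-N-methyl amide of 15-nor-ent-labda-7,12(E)-dien-14-oic acid | CON(C)C(=O)/C(C)=C/C[C@@H]1C(C)=CC[C@@H]2C(C)(C)CCC[C@@]12C | intermediate
23 | 17-hydroxy derivative of 22 | CON(C)C(=O)/C(C)=C/C[C@@H]1C(CO)=CC[C@@H]2C(C)(C)CCC[C@@]12C | intermediate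
24 | 17-acetoxy derivative of 22 | CON(C)C(=O)/C(C)=C/C[C@@H]1C(COC(C)=O)=CC[C@@H]2C(C)(C)CCC[C@@]12C | intermediate
25 | 17-acetoxy-6-oxo derivative of 22 | CON(C)C(=O)/C(C)=C/C[C@@H]1C(COC(C)=O)=CC(=O)[C@@H]2C(C)(C)CCC[C@@]12C | intermediate
26 | 6,17-dihydroxy-15-nor-ent-labda-7,12(E)-dien-14-al (6-OH syn to the C10 methyl) | O=C/C(C)=C/C[C@@H]1C(CO)=C[C@H](O)[C@@H]2C(C)(C)CCC[C@@]12C | intermediate
27 | ent-labda-7,12(E),14-triene-6,17-diol (6-OH syn to the C10 methyl) | C=C/C(C)=C/C[C@@H]1C(CO)=C[C@H](O)[C@@H]2C(C)(C)CCC[C@@]12C | intermediate
28 | [(1S,4S,4aR,8aS)-4-acetoxy-5,5,8a-trimethyl-1-[(2E)-3-methylpenta-2,4-dien-1-yl]-1,4,4a,5,6,7,8,8a-octahydronaphthalen-2-yl]methyl acetate | C=C/C(C)=C/C[C@@H]1C(COC(C)=O)=C[C@H](OC(C)=O)[C@@H]2C(C)(C)CCC[C@@]12C | target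

Total step count: 16. Longest linear sequence: 13 steps (steps 1–6 and 10–16, from (S)-carvone); steps 7–9 make the alkenyl iodide.

Steps most likely to fail

Step 3 may fail through premature reduction of the tertiary C4 radical (net hydrogenation of the isopropenyl group) or through intermolecular addition to a second acrylate before the 6-endo closure. The fallback sets out from 7: Markovnikov addition of anhydrous HBr to the isopropenyl group (CH2Cl2, −78 °C) should give the tertiary bromide F1. Slow addition of Bu3SnH with AIBN in refluxing benzene at high dilution then generates the same C4 radical under a low concentration of hydrogen donor, so that ring closure onto the acrylate precedes reduction. This tin-hydride radical cyclisation rejoins the route at 8.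

Step 13 may fail through sluggish or misdirected hydrogen abstraction, because the acetoxymethyl group lowers the electron density of the C7=C8 olefin and the C9 methine and C11 methylene are competing allylic sites. The fallback sets out from 22 and moves the chromium oxidation forward to the unfunctionalised olefin, which should give the 6-ketone F2. Reduction with NaBH4 and CeCl3 from the open face should give the 6-alcohol F3 (hydroxyl syn to the C10 methyl), and acetylation the 6-acetate F4. SeO2 with t-BuOOH then oxidises C17 to the allylic alcohol F5, and i-Bu2AlH as in step 14 reduces the amide and cleaves the acetate, so that the route is rejoined at 26.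

Step 6 may fail through incomplete conversion, because the C9 carbonyl is flanked by the quaternary C10 and the methyl-bearing C8 and the ylide can be consumed by reversible gamma-deprotonation at C6. The fallback sets out from 11: 1,2-addition of the small, weakly basic nucleophile Me3SiCH2Li in the presence of CeCl3 (THF, −78 °C) should give the beta-hydroxysilane F6. Acid-induced Peterson elimination (aqueous HF in MeCN) gives the same diene, so that the route is rejoined at 12.

Further compounds
F1 | step 3 | methyl 2-{[(1R,6S)-6-(2-bromopropan-2-yl)-1,3-dimethyl-2-oxocyclohex-3-en-1-yl]methyl}prop-2-enoate (tertiary bromide) | O=C1C(C)=CC[C@H](C(C)(C)Br)[C@@]1(C)CC(=C)C(=O)OC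
F2 | step 13 | 6-oxo derivative of 22 (7-en-6-one with C17 methyl) | CON(C)C(=O)/C(C)=C/C[C@@H]1C(C)=CC(=O)[C@@H]2C(C)(C)CCC[C@@]12C
F3 | step 13 | 6-hydroxy derivative of 22 (hydroxyl syn to the C10 methyl) | CON(C)C(=O)/C(C)=C/C[C@@H]1C(C)=C[C@H](O)[C@@H]2C(C)(C)CCC[C@@]12C
F4 | step 13 | 6-acetoxy derivative of 22 | CON(C)C(=O)/C(C)=C/C[C@@H]1C(C)=C[C@H](OC(C)=O)[C@@H]2C(C)(C)CCC[C@@]12C
F5 | step 13 | 6-acetoxy-17-hydroxy derivative of 22 | CON(C)C(=O)/C(C)=C/C[C@@H]1C(CO)=C[C@H](OC(C)=O)[C@@H]2C(C)(C)CCC[C@@]12C
F6 | step 6 | (4aR,8aR)-2,5,5,8a-tetramethyl-1-[(trimethylsilyl)methyl]-1,4,4a,5,6,7,8,8a-octahydronaphthalen-1-ol (C9 epimers) | C[Si](C)(C)CC1(O)C(C)=CC[C@@H]2C(C)(C)CCC[C@@]12C
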